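**Plan**

- Numbering (germacrane type): C10 is the methyl-bearing ether carbon; C1–C2–C3=C4 follows, with ester carbon C15 on C4; C5 is the ether CH, C6 the lactone O–CH, C7 the lactone CH (carrying C11, C12, C13), C8 the acyloxy CH, C9 the CH2. Ring A is the oxepine (O, C5, C4, C3, C2, C1, C10), ring B the oxepane (O, C5 to C10), ring C the lactone.
- Retrosynthetic cuts, in order: the C8 ester; then O6–C12 and C11–C12 with loss of CO. This is possible because O6–C6–C7–C11≡C13 is a 3-butyn-1-ol unit held trans on ring B and maps onto lactone ring C (O6–C12–C11(=C13)–C7–C6). Then C3=C4 (metathesis), C5–C6 (ketyl to acrylate), C7–C8 (allenylstannane to aldehyde) and O–C5 (alcohol to propiolate).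
- Forward order: the C10–O–C5 ether is made on linalool, the C6–C9 chain is attached, ring B closes, then ring A, then ring C; the side chain is esterified last.
- Stereochemistry: C10 from (S)-linalool; C7 from an (S)-propargylic alcohol through two anti chirality transfers; C8 from the syn-selective stannane addition; C5 and C6 from the samarium-mediated ring closure; the side-chain carbinol from a palladium-catalysed asymmetric etherification.

Key step: step 16

Assumption: (S)-(+)-linalool is bought in high enantiomeric purity, and the (R,R)-ligand of step 18 is taken to give the (S)-ether (if the sense is opposite, its enantiomer is used).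

**Route**

Step 1
Reactants: 1 (S)-(+)-linalool; 2 methyl propiolate
Product: 3 methyl (E)-3-[(S)-linalyloxy]acrylate
Conditions: PMe3 (10 mol%), CH2Cl2, 0 °C to rt
Reagents that add atoms: none
Why: Phosphine-catalysed oxa-Michael addition of the tertiary alcohol to the ynoate gives the (E)-β-alkoxyacrylate under neutral conditions, so the hindered C10–O–C5 ether is formed without touching the C10 stereocentre supplied by linalool.

Step 2
Reactants: 3 methyl (E)-3-[(S)-linalyloxy]acrylate
Product: 5 primary C8 alcohol, via B-alkyl-9-BBN adduct 4 (not isolated)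
Conditions: 9-BBN, THF, 0 °C to rt; then 30% H2O2, aq. NaOAc, 0 °C
Reagents that add atoms: hydrogen peroxide, OO
Why: Hydroboration–oxidation with the bulky borane is anti-Markovnikov and far faster at the monosubstituted vinyl group than at the trisubstituted alkene or the donor-substituted acrylate, and the buffered oxidation at low temperature avoids both Claisen rearrangement of the allyl vinyl ether and oxa-Michael closure of O8 onto C5.

Step 3
Reactants: 5 primary C8 alcohol
Product: 6 C8 aldehyde
Conditions: Dess–Martin periodinane, NaHCO3, CH2Cl2, 0 °C to rt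
Reagents that add atoms: none
Why: Dess–Martin oxidation stops at the aldehyde and, being buffered and free of amine base, does not trigger β-elimination of the vinylogous carbonate at C10.

Step 4
Reactants: 7 [(4-methoxybenzyl)oxy]acetaldehyde; 8 ethynylmagnesium bromide
Product: 9 rac-1-[(4-methoxybenzyl)oxy]but-3-yn-2-ol
Conditions: THF, −78 °C to 0 °C; aq. NH4Cl
Reagents that add atoms: none
Why: Grignard addition of the acetylide to the aldehyde gives the racemic propargylic alcohol that holds C6, C7, C11 and C13.

Step 5
Reactants: 9 rac-1-[(4-methoxybenzyl)oxy]but-3-yn-2-ol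
Product: 10 (S)-1-[(4-methoxybenzyl)oxy]but-3-yn-2-ol
Conditions: Burkholderia cepacia lipase, vinyl acetate, MTBE, rt, run to just past half conversion
Reagents that add atoms: none
Why: Lipase-catalysed kinetic resolution by transesterification: on the empirical large/medium-substituent model the enzyme acetylates the (R)-alcohol (alkoxymethyl large, ethynyl medium) and leaves the (S)-alcohol, whose carbinol carbon becomes C7.

Step 6
Reactants: 10 (S)-1-[(4-methoxybenzyl)oxy]but-3-yn-2-ol
Product: 11 (S)-propargylic mesylate
Conditions: MsCl, Et3N, CH2Cl2, −78 °C to 0 °C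
Reagents that add atoms: methanesulfonyl chloride, CS(=O)(=O)Cl
Why: Mesylation occurs at oxygen, so the carbinol configuration is retained and a propargylic leaving group is in place.

Step 7
Reactants: 11 (S)-propargylic mesylate
Product: 12 (P)-allenylstannane
Conditions: Bu3SnH, LiN(iPr)2, THF, 0 °C; CuBr·SMe2, −78 °C; then 11, −78 °C
Reagents that add atoms: tributyltin hydride, CCCC[SnH](CCCC)CCCC
Why: Anti SN2′ substitution of the propargylic mesylate by the stannylcuprate turns the carbinol stereocentre into the axis of the (P)-allenylstannane.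

Step 8
Reactants: 6 C8 aldehyde; 12 (P)-allenylstannane
Product: 13 homopropargylic alcohol (7S,8R,10S in target numbering)
Conditions: BF3·OEt2, CH2Cl2, −78 °C
Reagents that add atoms: none
Why: Lewis acid-promoted SE2′ addition of the allenylstannane to the aldehyde through an open transition state is anti to tin, which returns the axis to the C7 stereocentre with overall retention from 10, and syn-selective, which places O8 so that it will be cis to the ethynyl group on ring B.

Step 9
Reactants: 13 homopropargylic alcohol
Product: 14 O8 tert-butyldimethylsilyl ether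
Conditions: TBSOTf, 2,6-lutidine, CH2Cl2, −78 °C to 0 °C
Reagents that add atoms: tert-butyldimethylsilyl trifluoromethanesulfonate, CC(C)(C)[Si](C)(C)OS(=O)(=O)C(F)(F)F
Why: Silylation with the silyl triflate and a hindered pyridine base protects O8, which must stay inert in the carbonylation and could otherwise add to the acrylate to form a cyclic acetal.

Step 10
Reactants: 14 O8 tert-butyldimethylsilyl ether
Product: 15 primary C6 alcohol
Conditions: DDQ, CH2Cl2/pH 7 buffer, 0 °C
Reagents that add atoms: none
Why: DDQ oxidises the electron-rich benzyl ether to an oxocarbenium ion that is hydrolysed, which frees the primary C6 alcohol and leaves silyl ether, alkyne, alkenes and acrylate untouched.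

Step 11
Reactants: 15 primary C6 alcohol
Product: 17 ring B oxepane hydroxy ester, via α-ethynyl aldehyde 16 (not isolated)
Conditions: Dess–Martin periodinane, NaHCO3, CH2Cl2, 0 °C; filtration; then SmI2, MeOH, THF, 0 °C
Reagents that add atoms: none
Why: Dess–Martin oxidation followed at once by the SmI2-mediated ketyl–olefin cyclisation onto the (E)-β-alkoxyacrylate (7-exo-trig) closes ring B through a chelated chair-like transition state that gives the 2,3-trans product (C4 branch and O6 trans), with the C7 ethynyl group pseudo-equatorial so that O6 is trans to it and with the new C5 branch cis to the larger (homoprenyl) substituent on C10.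

Step 12
Reactants: 17 ring B oxepane hydroxy ester
Product: 18 O6,C13-bis(trimethylsilyl) oxepane ester
Conditions: TMSOTf, Et3N, Zn(OTf)2 (10 mol%), CH2Cl2, rt
Reagents that add atoms: trimethylsilyl trifluoromethanesulfonate, C[Si](C)(C)OS(=O)(=O)C(F)(F)F
Why: The silyl triflate with triethylamine silylates O6 and, through a zinc acetylide formed with catalytic Zn(OTf)2, the terminal alkyne, which shields both acidic sites from the amide base and the alkyne from the metathesis catalyst.

Step 13
Reactants: 18 O6,C13-bis(trimethylsilyl) oxepane ester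
Product: 21 α-methylene ester, via Mannich base 19 (not isolated), via trimethylammonium iodide 20 (not isolated)
Conditions: LiN(iPr)2, THF, −78 °C; CH2=NMe2+ I−, −78 to −20 °C; then MeI, CH2Cl2, rt; then aq. NaHCO3
Reagents that add atoms: dimethylmethyleneammonium iodide (Eschenmoser's salt), C=[N+](C)C.[I-]
Why: Mannich reaction of the ester enolate with the iminium salt at −78 °C, where loss of the β-alkoxide is slow, followed by quaternisation and E1cB loss of trimethylamine, installs the C4 methylene needed for metathesis.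

Step 14
Reactants: 21 α-methylene ester
Product: 22 bis(trimethylsilyl) 11-oxabicyclo[4.4.1]undecene ester
Conditions: second-generation Hoveyda–Grubbs catalyst (10 mol%), toluene (high dilution), 80 °C
Reagents that add atoms: none
Why: Ring-closing metathesis between the prenyl terminus and the 1,1-disubstituted acrylate, driven by loss of isobutene, forms the cis C3=C4 enoate of ring A, and only the oxepane with the C5 and C10 branches cis can bridge.

Step 15
Reactants: 22 bis(trimethylsilyl) 11-oxabicyclo[4.4.1]undecene ester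
Product: 23 trans 6-hydroxy-7-ethynyl bicyclic ester with 8-OTBS
Conditions: K2CO3, MeOH, 0 °C to rt
Reagents that add atoms: none
Why: Potassium carbonate in methanol cleaves the alkynyl C–Si bond and the trimethylsilyl ether at once, whereas the hindered tert-butyldimethylsilyl ether and the methyl ester stay, and the O6 alkoxide cannot reach C15 because it lies anti to C4.

Step 16
Reactants: 23 trans 6-hydroxy-7-ethynyl bicyclic ester with 8-OTBS
Product: 24 8-O-silyl α-methylene lactone
Conditions: PdCl2 (5 mol%), SnCl2 (5 mol%), PPh3 (10 mol%), CO (7 atm), MeCN, 75 °C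
Reagents that add atoms: carbon monoxide, [C-]#[O+]
Why: The phosphine-ligated PdCl2/SnCl2 catalyst takes up CO and the C6 hydroxyl to give an alkoxycarbonyl complex of divalent palladium (with release of HCl), which adds syn across the tethered C11≡C13 triple bond and is then freed from the vinyl carbon by protonolysis, which regenerates the chloride catalyst. The closest known reaction is the palladium-catalysed cyclocarbonylation of 3-butyn-1-ols, which converts trans-2-ethynylcycloalkanols into trans-fused α-methylene-γ-butyrolactones. Ring C closes in a 5-exo-dig mode, C11–C12 forming after O6–C12. No stereocentre is created: the trans ring fusion is inherited from C6 and C7, and syn acylpalladation followed by protonolysis can only leave the exocyclic CH2. The step needs O6 to react and not O8, exo and not endo closure, and tolerance of the enoate: the silyl ether blocks O8, the two-atom tether between O6 and the alkyne enforces exo closure, and the near-neutral conditions leave the C3=C4 ester and the silyl ether alone.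

Step 17
Reactants: 24 8-O-silyl α-methylene lactone
Product: 25 C8 alcohol of the tricyclic core
Conditions: HF·pyridine, pyridine, THF, 0 °C to rt
Reagents that add atoms: none
Why: Fluoride desilylation under buffered, non-basic conditions frees O8 without translactonisation to the cis-disposed O8 and without conjugate addition to the methylene lactone.

Step 18
Reactants: 26 2-methyl-2-vinyloxirane; 27 4-methoxybenzyl alcohol
Product: 28 (S)-2-[(4-methoxybenzyl)oxy]-2-methylbut-3-en-1-ol
Conditions: Pd2(dba)3·CHCl3 (1 mol%), (1R,2R)-N,N′-bis(2-diphenylphosphinobenzoyl)cyclohexane-1,2-diamine (3 mol%), Et3B (1 mol%), CH2Cl2, rt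
Reagents that add atoms: none
Why: Palladium-catalysed dynamic kinetic asymmetric allylic etherification: the racemic vinyl epoxide ionises to equilibrating π-allyl complexes of divalent palladium and the borate-bound alcohol is delivered to the tertiary terminus inside the chiral pocket, which sets the carbinol stereocentre.

Step 19
Reactants: 28 (S)-2-[(4-methoxybenzyl)oxy]-2-methylbut-3-en-1-ol
Product: 29 (S)-2-[(4-methoxybenzyl)oxy]-2-methylbut-3-enoic acid
Conditions: TEMPO (cat.), NaOCl (cat.), NaClO2, MeCN/pH 6.7 phosphate buffer, 35 °C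
Reagents that add atoms: sodium chlorite, [Na+].[O-]Cl=O
Why: Nitroxyl-catalysed oxidation to the aldehyde with in situ chlorite oxidation gives the acid at near-neutral pH, and the low steady-state hypochlorite concentration spares the vinyl group and the anisyl ring.

Step 20
Reactants: 25 C8 alcohol of the tricyclic core; 29 (S)-2-[(4-methoxybenzyl)oxy]-2-methylbut-3-enoic acid
Product: 31 O-(4-methoxybenzyl) ether of the target, via mixed anhydride 30 (not isolated)
Conditions: 2,4,6-trichlorobenzoyl chloride, Et3N, THF, rt; then 25, DMAP, toluene, rt to 40 °C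
Reagents that add atoms: none
Why: Yamaguchi esterification through the mixed aromatic anhydride and its acylpyridinium ion acylates the hindered C8 hydroxyl at oxygen, so C8 keeps its configuration.

Step 21
Reactants: 31 O-(4-methoxybenzyl) ether of the target
Product: 32 target CNP0325750.1
Conditions: DDQ, CH2Cl2/pH 7 buffer, 0 °C to rt
Reagents that add atoms: none
Why: Oxidative cleavage of the 4-methoxybenzyl ether with buffered DDQ releases the tertiary alcohol under neutral conditions that leave the methylene lactone, the enoate and the vinyl group intact.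

**Compound list**

Where "target numbering" is stated, descriptors refer to the numbering in the plan. The C7 descriptor alternates with the substituents on O6 and O8; the geometry at C7 does not change.

1 | (S)-(+)-linalool, (3S)-3,7-dimethylocta-1,6-dien-3-ol | C=C[C@](O)(C)CCC=C(C)C | starting material
2 | methyl propiolate | C#CC(=O)OC | starting material
3 | methyl (E)-3-{[(3S)-3,7-dimethylocta-1,6-dien-3-yl]oxy}prop-2-enoate | C=C[C@](O/C=C/C(=O)OC)(C)CCC=C(C)C | intermediate
4 | B-alkyl-9-borabicyclo[3.3.1]nonane from 3 (boron on C8) | C1CCC2CCCC1B2CC[C@](O/C=C/C(=O)OC)(C)CCC=C(C)C | intermediate (not isolated)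
5 | methyl (E)-3-{[(3S)-1-hydroxy-3,7-dimethyloct-6-en-3-yl]oxy}prop-2-enoate | OCC[C@](O/C=C/C(=O)OC)(C)CCC=C(C)C | intermediate
6 | methyl (E)-3-{[(3S)-3,7-dimethyl-1-oxooct-6-en-3-yl]oxy}prop-2-enoate | O=CC[C@](O/C=C/C(=O)OC)(C)CCC=C(C)C | intermediate
7 | [(4-methoxybenzyl)oxy]acetaldehyde | COc1ccc(COCC=O)cc1 | starting material
8 | ethynylmagnesium bromide | C#C[Mg]Br | starting material
9 | rac-1-[(4-methoxybenzyl)oxy]but-3-yn-2-ol | COc1ccc(COCC(O)C#C)cc1 | intermediate
10 | (S)-1-[(4-methoxybenzyl)oxy]but-3-yn-2-ol | C#C[C@H](O)COCc1ccc(OC)cc1 | intermediate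
11 | (S)-1-[(4-methoxybenzyl)oxy]but-3-yn-2-yl methanesulfonate | C#C[C@H](OS(C)(=O)=O)COCc1ccc(OC)cc1 | intermediate
12 | (P)-tributyl{4-[(4-methoxybenzyl)oxy]buta-1,2-dien-1-yl}stannane | [H]C([Sn](CCCC)(CCCC)CCCC)=[C@]=C([H])COCc1ccc(OC)cc1 | intermediate
13 | methyl (E)-3-{[(2S,3R,5S)-2-ethynyl-3-hydroxy-1-[(4-methoxybenzyl)oxy]-5,9-dimethyldec-8-en-5-yl]oxy}prop-2-enoate (target numbering 7S,8R,10S) | C#C[C@@H](COCc1ccc(OC)cc1)[C@H](O)C[C@](O/C=C/C(=O)OC)(C)CCC=C(C)C | intermediate
14 | 3-O-(tert-butyldimethylsilyl) ether of 13 (target numbering 7S,8R,10S) | C#C[C@@H](COCc1ccc(OC)cc1)[C@H](O[Si](C)(C)C(C)(C)C)C[C@](O/C=C/C(=O)OC)(C)CCC=C(C)C | intermediate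
15 | methyl (E)-3-{[(2S,3R,5S)-3-[(tert-butyldimethylsilyl)oxy]-2-ethynyl-1-hydroxy-5,9-dimethyldec-8-en-5-yl]oxy}prop-2-enoate | C#C[C@@H](CO)[C@H](O[Si](C)(C)C(C)(C)C)C[C@](O/C=C/C(=O)OC)(C)CCC=C(C)C | intermediate
16 | the corresponding C6 aldehyde, (2R,3R,5S)-3-silyloxy-2-ethynyl-1-oxo analogue of 15 | C#C[C@@H](C=O)[C@H](O[Si](C)(C)C(C)(C)C)C[C@](O/C=C/C(=O)OC)(C)CCC=C(C)C | intermediate (not isolated)
17 | methyl 2-[(2R,3S,4S,5R,7S)-5-[(tert-butyldimethylsilyl)oxy]-4-ethynyl-3-hydroxy-7-methyl-7-(4-methylpent-3-en-1-yl)oxepan-2-yl]acetate | CC(C)(C)[Si](C)(C)O[C@@H]1C[C@](C)(CCC=C(C)C)O[C@H](CC(=O)OC)[C@@H](O)[C@@H]1C#C | intermediate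
18 | methyl 2-[(2R,3S,4R,5R,7S)-5-[(tert-butyldimethylsilyl)oxy]-7-methyl-7-(4-methylpent-3-en-1-yl)-3-[(trimethylsilyl)oxy]-4-[(trimethylsilyl)ethynyl]oxepan-2-yl]acetate | CC(C)(C)[Si](C)(C)O[C@@H]1C[C@](C)(CCC=C(C)C)O[C@H](CC(=O)OC)[C@@H](O[Si](C)(C)C)[C@@H]1C#C[Si](C)(C)C | intermediate
19 | α-(dimethylaminomethyl) ester from 18 (both C4 epimers) | CC(C)(C)[Si](C)(C)O[C@@H]1C[C@](C)(CCC=C(C)C)O[C@H](C(CN(C)C)C(=O)OC)[C@@H](O[Si](C)(C)C)[C@@H]1C#C[Si](C)(C)C | intermediate (not isolated)
20 | trimethylammonium iodide of 19 | CC(C)(C)[Si](C)(C)O[C@@H]1C[C@](C)(CCC=C(C)C)O[C@H](C(C[N+](C)(C)C)C(=O)OC)[C@@H](O[Si](C)(C)C)[C@@H]1C#C[Si](C)(C)C.[I-] | intermediate (not isolated)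
21 | methyl 2-[(2R,3S,4R,5R,7S)-5-[(tert-butyldimethylsilyl)oxy]-7-methyl-7-(4-methylpent-3-en-1-yl)-3-[(trimethylsilyl)oxy]-4-[(trimethylsilyl)ethynyl]oxepan-2-yl]prop-2-enoate | CC(C)(C)[Si](C)(C)O[C@@H]1C[C@](C)(CCC=C(C)C)O[C@H](C(=C)C(=O)OC)[C@@H](O[Si](C)(C)C)[C@@H]1C#C[Si](C)(C)C | intermediate
22 | methyl (1R,6S,8R,9R,10S)-8-[(tert-butyldimethylsilyl)oxy]-6-methyl-10-[(trimethylsilyl)oxy]-9-[(trimethylsilyl)ethynyl]-11-oxabicyclo[4.4.1]undec-2-ene-2-carboxylate | CC(C)(C)[Si](C)(C)O[C@@H]1C[C@]2(C)CCC=C(C(=O)OC)[C@@H](O2)[C@@H](O[Si](C)(C)C)[C@@H]1C#C[Si](C)(C)C | intermediate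
23 | methyl (1R,6S,8R,9S,10S)-8-[(tert-butyldimethylsilyl)oxy]-9-ethynyl-10-hydroxy-6-methyl-11-oxabicyclo[4.4.1]undec-2-ene-2-carboxylate (6-OH trans, 8-OSi cis to the 7-ethynyl group) | CC(C)(C)[Si](C)(C)O[C@@H]1C[C@]2(C)CCC=C(C(=O)OC)[C@@H](O2)[C@@H](O)[C@@H]1C#C | intermediate
24 | 8-O-(tert-butyldimethylsilyl) ether of the tricyclic core: 5,10-epoxy bridge, trans-fused 6,12-lactone with 11(13)-methylene, methyl 15-ester (target numbering 5R,6S,7S,8R,10S) | CC(C)(C)[Si](C)(C)O[C@@H]1C[C@]2(C)CCC=C(C(=O)OC)[C@@H](O2)[C@H]2OC(=O)C(=C)[C@@H]21 | intermediate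
25 | 8-hydroxy tricyclic core (target numbering 5R,6S,7R,8R,10S) | O[C@@H]1C[C@]2(C)CCC=C(C(=O)OC)[C@@H](O2)[C@H]2OC(=O)C(=C)[C@@H]21 | intermediate
26 | 2-methyl-2-vinyloxirane (racemic) | C=CC1(C)CO1 | starting material
27 | 4-methoxybenzyl alcohol | COc1ccc(CO)cc1 | starting material
28 | (S)-2-[(4-methoxybenzyl)oxy]-2-methylbut-3-en-1-ol | C=C[C@](C)(OCc1ccc(OC)cc1)CO | intermediate
29 | (S)-2-[(4-methoxybenzyl)oxy]-2-methylbut-3-enoic acid | C=C[C@](C)(OCc1ccc(OC)cc1)C(=O)O | intermediate
30 | mixed anhydride of 29 with 2,4,6-trichlorobenzoic acid | C=C[C@](C)(OCc1ccc(OC)cc1)C(=O)OC(=O)c1c(Cl)cc(Cl)cc1Cl | intermediate (not isolated)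
31 | 8-O-[(S)-2-[(4-methoxybenzyl)oxy]-2-methylbut-3-enoyl] ester of 25 | C=C[C@](C)(OCc1ccc(OC)cc1)C(=O)O[C@@H]1C[C@]2(C)CCC=C(C(=O)OC)[C@@H](O2)[C@H]2OC(=O)C(=C)[C@@H]21 | intermediate
32 | CNP0325750.1, 8-O-[(S)-2-hydroxy-2-methylbut-3-enoyl] ester of 25 (target numbering 5R,6S,7R,8R,10S) | C=C[C@](C)(O)C(=O)O[C@@H]1C[C@]2(C)CCC=C(C(=O)OC)[C@@H](O2)[C@H]2OC(=O)C(=C)[C@@H]21 | target

**Step count and risks**

Total: 21 steps. Longest linear sequence: 16 steps (steps 4–17, 20 and 21, counted from aldehyde 7).

Steps most likely to fail: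

Step 11. The α-ethynyl aldehyde 16 may isomerise to the allenyl aldehyde or lose silanol before the ketyl forms, and the ketyl may add to the wrong face of the acrylate. Fallback: setting out from alcohol 15, the aldehyde is avoided. With Ir[dF(CF3)ppy]2(dtbbpy)PF6, quinuclidine and tetrabutylammonium dihydrogen phosphate in MeCN under blue light, hydrogen-atom abstraction from the carbinol C6–H gives the α-hydroxyalkyl radical. This closes onto the β-alkoxyacrylate in a Giese-type 7-exo cyclisation and returns to the route at oxepane 17 (no new compound: F0).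

Step 14. Initiation at the trisubstituted prenyl end may be slow and turnover onto the electron-poor 1,1-disubstituted alkene poor, so that oligomerisation or enyne metathesis at the silylalkyne competes. Fallback: setting out from ester 18 (which also bypasses the enolate Mannich sequence of step 13), C-phosphorylation of the lithium enolate with diethyl chlorophosphate (excess LiN(iPr)2, −78 °C to rt, by 1,3-shift of the first-formed ketene acetal phosphate) gives the α-phosphono ester F1. Ozonolysis of its prenyl alkene (−78 °C, Me2S) gives the aldehyde F2. LiCl and DBU in MeCN at high dilution then close ring A by intramolecular Horner–Wadsworth–Emmons olefination and return to 22.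

Step 16. HCl set free at the metal may cleave the silyl ether or hydrate the alkyne, and the hindered C6 hydroxyl may be slow to form the alkoxycarbonyl complex. Fallback: setting out from 23, Markovnikov iodoboration–protonolysis (B-iodo-9-BBN, hexane, 0 °C; then AcOH) gives the 2-iodoalkene F3. Pd(PPh3)4, CO (1 atm) and K2CO3 in MeCN then join O6 and C11 through CO by oxidative addition to zerovalent palladium, CO insertion and capture of the acyl complex by O6, and return to 24.

**Further compounds**

F0 | step 11 | none | none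
F1 | step 14 | methyl 2-(diethoxyphosphoryl)-2-[oxepan-2-yl]acetate analogue of 18 (both C4 epimers) | CC(C)(C)[Si](C)(C)O[C@@H]1C[C@](C)(CCC=C(C)C)O[C@H](C(P(=O)(OCC)OCC)C(=O)OC)[C@@H](O[Si](C)(C)C)[C@@H]1C#C[Si](C)(C)C
F2 | step 14 | C3 aldehyde from F1 (7-(3-oxopropyl)oxepane) | CC(C)(C)[Si](C)(C)O[C@@H]1C[C@](C)(CCC=O)O[C@H](C(P(=O)(OCC)OCC)C(=O)OC)[C@@H](O[Si](C)(C)C)[C@@H]1C#C[Si](C)(C)C
F3 | step 16 | 7-(1-iodovinyl) analogue of 23 | CC(C)(C)[Si](C)(C)O[C@@H]1C[C@]2(C)CCC=C(C(=O)OC)[C@@H](O2)[C@@H](O)[C@@H]1C(I)=C
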